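**Plan**

- Retrosynthesis: the two ring B benzyl ethers are cut first; then, in each ring A (C1 arm, C3 OH, C5 OMe, C6 bridge), the bonds C6–C1 and C2–C3 are cut, so that C1 and C2 leave with the arm as a nitroalkene.
- The feature that allows this: the bridge CH2 together with C6, C5(OMe), C4 and C3(OH) of both rings A is one nine-carbon chain oxygenated at its 1, 3, 7 and 9 positions, a glutarate extended by acetate at both ends and usable as a bis(1,3-dimethoxy-1-silyloxy diene).
- Forward, arm: dihydroferulic acid is benzylated, reduced to the aldehyde, and taken through nitroaldol addition and dehydration to the (E)-nitroalkene.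
- Forward, chain: glutaryl chloride and Meldrum's acid give the bis(keto ester), then the bis(enol ether), then the bis(silyl ketene acetal).
- Both rings A close in one operation by twofold [4+2] addition and aromatization with loss of Me3SiOH, MeOH and HNO2; hydrogenolysis of the benzyl ethers ends the route.
- Stereochemistry: the target has no stereocentre; centres formed in steps 3 and 8 are erased, so only alkene geometry (steps 4, 6, 7) and the regiochemistry of step 8 need control.

Key step: step 8

Remark: the geometry of the two ketene acetal C=C bonds of the bis-diene is left undefined because these carbons become the phenol carbons; the cycloadduct and the nitro ketone of step 8 are diastereomer mixtures whose sp3 centres all vanish on aromatization.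

**Route**

Step 1
Reactants: 1 dihydroferulic acid [3-(4-hydroxy-3-methoxyphenyl)propanoic acid]
Product: 2 benzyl 3-[4-(benzyloxy)-3-methoxyphenyl]propanoate
Conditions: BnBr (2.3 equiv), K2CO3 (3 equiv), DMF, 60 °C
Reagents that add atoms: benzyl bromide, BrCc1ccccc1
Why: Williamson etherification of the phenoxide and SN2 alkylation of the carboxylate run together under K2CO3, so one operation masks the ring B phenol and gives an ester suited to partial reduction.

Step 2
Reactants: 2 benzyl 3-[4-(benzyloxy)-3-methoxyphenyl]propanoate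
Product: 3 3-[4-(benzyloxy)-3-methoxyphenyl]propanal
Conditions: i-Bu2AlH (1.05 equiv), CH2Cl2, −78 °C; MeOH, then aq. KNaC4H4O6 (Rochelle salt)
Reagents that add atoms: none
Why: Partial ester reduction by diisobutylaluminium hydride at −78 °C should stop at the aluminium hemiacetal, which releases the aldehyde only on aqueous work-up, and the aryl benzyl ether is inert to the hydride.

Step 3
Reactants: 3 3-[4-(benzyloxy)-3-methoxyphenyl]propanal; 4 nitromethane
Product: 5 rac-4-[4-(benzyloxy)-3-methoxyphenyl]-1-nitrobutan-2-ol
Conditions: MeNO2 (5 equiv), KOt-Bu (10 mol %), THF/t-BuOH, 0 °C to rt; aq. NH4Cl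
Reagents that add atoms: none
Why: Henry (nitroaldol) addition of the nitronate to an unhindered aliphatic aldehyde is reliable under catalytic base, and the carbinol centre, formed racemic, is removed in the next step.

Step 4
Reactants: 5 rac-4-[4-(benzyloxy)-3-methoxyphenyl]-1-nitrobutan-2-ol
Product: 7 1-(benzyloxy)-2-methoxy-4-[(E)-4-nitrobut-3-en-1-yl]benzene, via nitro mesylate 6 (not isolated)
Conditions: MsCl (1.2 equiv), Et3N (2.5 equiv), CH2Cl2, −20 to 0 °C
Reagents that add atoms: none
Why: Mesylation of the β-nitro alcohol followed by E1cB elimination through the nitronate should give the conjugated nitroalkene in its thermodynamically preferred (E) geometry, the low temperature limiting base-induced shift of the double bond out of conjugation.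

Step 5
Reactants: 8 glutaryl chloride (pentanedioyl dichloride); 9 Meldrum's acid (2,2-dimethyl-1,3-dioxane-4,6-dione, 2.1 equiv)
Product: 11 dimethyl 3,7-dioxononanedioate, via bis(acyl Meldrum's acid) 10 (not isolated)
Conditions: pyridine (4.4 equiv), CH2Cl2, 0 °C to rt; 1 M HCl wash; then MeOH, reflux
Reagents that add atoms: methanol, CO
Why: C-acylation of the Meldrum's acid enolate by each acid chloride, followed by methanolysis of the acyl Meldrum's acid with loss of acetone and CO2, is the standard one-flask conversion of an acid chloride into a methyl β-keto ester.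

Step 6
Reactants: 11 dimethyl 3,7-dioxononanedioate
Product: 13 dimethyl (2E,6E)-3,7-dimethoxynona-2,6-dienedioate, via bis(dimethyl ketal) 12 (not isolated)
Conditions: HC(OMe)3 (6 equiv), TsOH·H2O (5 mol %), MeOH, rt; then toluene, 110 °C, MeOH distilled off
Reagents that add atoms: trimethyl orthoformate, COC(OC)OC
Why: Acid-catalysed ketalization of each ketone by the orthoformate and loss of methanol toward the ester gives the conjugated enol ether as its thermodynamic (E) isomer, as in the preparation of methyl (E)-3-methoxybut-2-enoate, and fast ketalization should keep the 1,5-diketone from intramolecular aldol condensation.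

Step 7
Reactants: 13 dimethyl (2E,6E)-3,7-dimethoxynona-2,6-dienedioate
Product: 14 (3Z,6Z)-1,3,7,9-tetramethoxy-1,9-bis(trimethylsilyloxy)nona-1,3,6,8-tetraene
Conditions: LiN(i-Pr)2 (2.3 equiv), THF, −78 °C; Me3SiCl (2.6 equiv), −78 to 0 °C; pentane, filtration under Ar, used crude
Reagents that add atoms: chlorotrimethylsilane, C[Si](C)(C)Cl
Why: Kinetic γ-deprotonation of each (E)-3-methoxy enoate (the C4 and C6 methylenes lie syn to the ester carbonyls) and O-silylation of the dienolates is the standard preparation of 1,3-dialkoxy-1-silyloxybuta-1,3-dienes, and the central CH2 should take the outward position on each new C=C, the geometry that can reach the s-cis conformation.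

Step 8
Reactants: 14 (3Z,6Z)-1,3,7,9-tetramethoxy-1,9-bis(trimethylsilyloxy)nona-1,3,6,8-tetraene; 7 1-(benzyloxy)-2-methoxy-4-[(E)-4-nitrobut-3-en-1-yl]benzene (2.3 equiv)
Product: 17 4,4'-methylenebis{3-[2-(4-benzyloxy-3-methoxyphenyl)ethyl]-5-methoxyphenol}, via twofold cycloadduct 15 (not isolated), via bis(nitro ketone) 16 (not isolated)
Conditions: toluene, 0 to 40 °C, Ar; then 0.1 M aq. HCl/THF, 0 °C; then DBU (4 equiv), THF, rt to 50 °C, Ar
Reagents that add atoms: none
Why: Each 1,3-dimethoxy-1-silyloxy diene unit of 14 adds to the electron-poor (E)-nitroalkene 7 in a polar, asynchronous [4+2] cycloaddition (normal-demand Diels–Alder reaction, at its stepwise limit a vinylogous Mukaiyama–Michael addition followed by closure of the nitronate carbon onto the silyloxycarbenium carbon), the closest known reaction type being the benzannulation of 1,3-dioxygenated silyloxy dienes with nitroalkenes in which nitro steers the regiochemistry and then leaves as HNO2. Each ring A closes as a six-membered carbocycle in this intermolecular [4+2] mode, the ring-forming bonds being C6–C1 (diene carbon next to the central CH2 to the carbon β to nitro) and C3–C2 (ketene acetal carbon to the nitro-bearing carbon). The selectivity the step needs is regiochemical and is secured by polarity: the three donor oxygens place the largest HOMO coefficient on the diene terminus beside the central CH2 and the nitro group places the largest LUMO coefficient on its β carbon, so the arm ends up next to the bridge and the future hydroxyl para to it. The sp3 centres of 15 (set by the endo or exo approach and the (E) geometry of 7) need no control, because none survives and the target has no stereocentre. Dilute acid then hydrolyses each C(OMe)(OSiMe3) carbon to the ketone of a 3-methoxy-6-nitrocyclohex-2-enone (16) with loss of Me3SiOH and MeOH while the vinylogous ester methoxy stays, and DBU removes HNO2 through the dienol tautomer in which the C–NO2 carbon is sp3 and allylic, the gain of aromaticity making this loss irreversible. The product therefore carries a free OH at C3 and OMe at C5 of each ring A without any protecting group step on these rings.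

Step 9
Reactants: 17 4,4'-methylenebis{3-[2-(4-benzyloxy-3-methoxyphenyl)ethyl]-5-methoxyphenol}
Product: 18 4,4'-methylenebis{3-[2-(4-hydroxy-3-methoxyphenyl)ethyl]-5-methoxyphenol} (CNP0079383.0)
Conditions: H2 (1 atm), Pd/C (10 wt % Pd), EtOAc/MeOH, rt
Reagents that add atoms: none
Why: Hydrogenolysis of aryl benzyl ethers over palladium on carbon is selective for the O–CH2Ph bonds and should leave the diarylmethane bridge, the bibenzyl chains and the methyl ethers untouched.

**Compound list**

1 | dihydroferulic acid, 3-(4-hydroxy-3-methoxyphenyl)propanoic acid | COc1cc(CCC(=O)O)ccc1O | starting material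
2 | benzyl 3-[4-(benzyloxy)-3-methoxyphenyl]propanoate | COc1cc(CCC(=O)OCc2ccccc2)ccc1OCc1ccccc1 | intermediate
3 | 3-[4-(benzyloxy)-3-methoxyphenyl]propanal | COc1cc(CCC=O)ccc1OCc1ccccc1 | intermediate
4 | nitromethane | C[N+](=O)[O-] | starting material
5 | rac-4-[4-(benzyloxy)-3-methoxyphenyl]-1-nitrobutan-2-ol (racemic) | COc1cc(CCC(O)C[N+](=O)[O-])ccc1OCc1ccccc1 | intermediate
6 | rac-4-[4-(benzyloxy)-3-methoxyphenyl]-1-nitrobutan-2-yl methanesulfonate (racemic) | COc1cc(CCC(C[N+](=O)[O-])OS(C)(=O)=O)ccc1OCc1ccccc1 | intermediate (not isolated)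
7 | 1-(benzyloxy)-2-methoxy-4-[(E)-4-nitrobut-3-en-1-yl]benzene | COc1cc(CC/C=C/[N+](=O)[O-])ccc1OCc1ccccc1 | intermediate
8 | glutaryl chloride | O=C(Cl)CCCC(Cl)=O | starting material
9 | Meldrum's acid, 2,2-dimethyl-1,3-dioxane-4,6-dione | CC1(C)OC(=O)CC(=O)O1 | starting material
10 | 5,5'-(1,5-dihydroxypentane-1,5-diylidene)bis(2,2-dimethyl-1,3-dioxane-4,6-dione), enol form of the bis(acyl Meldrum's acid) | CC1(C)OC(=O)C(=C(O)CCCC(O)=C2C(=O)OC(C)(C)OC2=O)C(=O)O1 | intermediate (not isolated)
11 | dimethyl 3,7-dioxononanedioate | COC(=O)CC(=O)CCCC(=O)CC(=O)OC | intermediate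
12 | dimethyl 3,3,7,7-tetramethoxynonanedioate | COC(=O)CC(OC)(OC)CCCC(OC)(OC)CC(=O)OC | intermediate (not isolated)
13 | dimethyl (2E,6E)-3,7-dimethoxynona-2,6-dienedioate | COC(=O)/C=C(/OC)CCC/C(OC)=C\C(=O)OC | intermediate
14 | (3Z,6Z)-1,3,7,9-tetramethoxy-1,9-bis(trimethylsilyloxy)nona-1,3,6,8-tetraene (ketene acetal geometry undefined) | COC(O[Si](C)(C)C)=C/C(OC)=C/C/C=C(OC)/C=C(OC)O[Si](C)(C)C | intermediate
15 | bis{6-[2-(4-benzyloxy-3-methoxyphenyl)ethyl]-2,4-dimethoxy-5-nitro-4-(trimethylsilyloxy)cyclohex-2-en-1-yl}methane (mixture of diastereomers) | COC1(O[Si](C)(C)C)C=C(OC)C(CC2C(OC)=CC(OC)(O[Si](C)(C)C)C([N+](=O)[O-])C2CCc2ccc(OCc3ccccc3)c(OC)c2)C(CCc2ccc(OCc3ccccc3)c(OC)c2)C1[N+](=O)[O-] | intermediate (not isolated)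
16 | 4,4'-methylenebis{5-[2-(4-benzyloxy-3-methoxyphenyl)ethyl]-3-methoxy-6-nitrocyclohex-2-en-1-one} (mixture of diastereomers) | O=C1C=C(OC)C(CC2C(OC)=CC(=O)C([N+](=O)[O-])C2CCc2ccc(OCc3ccccc3)c(OC)c2)C(CCc2ccc(OCc3ccccc3)c(OC)c2)C1[N+](=O)[O-] | intermediate (not isolated)
17 | 4,4'-methylenebis{3-[2-(4-benzyloxy-3-methoxyphenyl)ethyl]-5-methoxyphenol} | COc1cc(CCc2cc(O)cc(OC)c2Cc2c(CCc3ccc(OCc4ccccc4)c(OC)c3)cc(O)cc2OC)ccc1OCc1ccccc1 | intermediate
18 | 4,4'-methylenebis{3-[2-(4-hydroxy-3-methoxyphenyl)ethyl]-5-methoxyphenol} | COc1cc(CCc2cc(O)cc(OC)c2Cc2c(CCc3ccc(O)c(OC)c3)cc(O)cc2OC)ccc1O | target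

**Count and risks**

Total steps: 9. Longest linear sequence: 6 (steps 1, 2, 3, 4, 8, 9); the diene branch contributes 5 (steps 5, 6, 7, 8, 9).

Step 8 (most likely to fail). After the first ring has formed, the second diene unit may be protonated or desilylated before it adds. Open-chain Michael adducts may be silylated instead of closing. The nitro ketone may rest as its nitronate, so that loss of nitrous acid stays incomplete. The fallback keeps 14 and the same ring-forming bonds but replaces the nitroalkene by an alkyne carrying an ester. It sets out from aldehyde 3 and comes back at 17. Seyferth–Gilbert homologation of 3 with dimethyl (1-diazo-2-oxopropyl)phosphonate (K2CO3, MeOH) should give 1-(benzyloxy)-4-(but-3-yn-1-yl)-2-methoxybenzene F1. Deprotonation with n-BuLi and trapping with methyl chloroformate should give methyl 5-[4-(benzyloxy)-3-methoxyphenyl]pent-2-ynoate F2. Heating 14 with F2 (toluene, 110 °C) should give, with the same polarity-controlled regiochemistry, the twofold cycloadduct dimethyl 3,3'-methylenebis{2-[2-(4-benzyloxy-3-methoxyphenyl)ethyl]-4,6-dimethoxy-6-(trimethylsilyloxy)cyclohexa-1,4-diene-1-carboxylate} F3. This should aromatize by 1,4-loss of methanol and lose its silyl groups on acidic work-up to dimethyl 3,3'-methylenebis{2-[2-(4-benzyloxy-3-methoxyphenyl)ethyl]-6-hydroxy-4-methoxybenzoate} F4. Saponification (KOH, aqueous DMSO, heat) should give 3,3'-methylenebis{2-[2-(4-benzyloxy-3-methoxyphenyl)ethyl]-6-hydroxy-4-methoxybenzoic acid} F5. Decarboxylation of this ortho-hydroxy, para-methoxy acid on acidification and warming returns the route to 17.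

Step 7. Deprotonation at the second enoate arm may stay incomplete, silylation may occur on carbon, and silyl groups may be lost by hydrolysis while the lithium salts are removed; each of these leaves material with only one diene unit that cannot be purified. The fallback takes the bridge carbon out of the diene. It sets out from nitroalkene 7 and comes back at 17. Commercial 1,3-dimethoxy-1-(trimethylsilyloxy)buta-1,3-diene should add to 7 under the conditions of step 8 to give 1-(benzyloxy)-4-{2-[3,5-dimethoxy-2-nitro-3-(trimethylsilyloxy)cyclohex-4-en-1-yl]ethyl}-2-methoxybenzene F6. Dilute acid should convert it into 5-[2-(4-benzyloxy-3-methoxyphenyl)ethyl]-3-methoxy-6-nitrocyclohex-2-en-1-one F7, and DBU into 3-[2-(4-benzyloxy-3-methoxyphenyl)ethyl]-5-methoxyphenol F8. Two molecules of F8 would then be joined at the carbon para to the hydroxyl with paraformaldehyde (0.5 equiv) under acid catalysis, by hydroxymethylation followed by Friedel–Crafts alkylation of the second phenol, which gives 17. Bridging ortho to the hydroxyl would compete and would have to be separated by chromatography.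

Step 5. After the first acylation, the enol oxygen of the acyl Meldrum's acid may close onto the remaining acid chloride to a six-membered enol lactone, so that only one keto ester arm is built. The fallback sets out from glutaryl chloride 8 and comes back at 11. With N,O-dimethylhydroxylamine hydrochloride and pyridine, 8 should give the bis(N-methoxy-N-methyl amide) N1,N5-dimethoxy-N1,N5-dimethylpentanediamide F9. Addition of the lithium enolate of methyl acetate (MeOAc, LiN(i-Pr)2, THF, −78 °C) forms chelated tetrahedral intermediates that should release the bis(β-keto ester) 11 only on aqueous work-up.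

**Further compounds**

F1 | step 8 | 1-(benzyloxy)-4-(but-3-yn-1-yl)-2-methoxybenzene | COc1cc(CCC#C)ccc1OCc1ccccc1
F2 | step 8 | methyl 5-[4-(benzyloxy)-3-methoxyphenyl]pent-2-ynoate | COC(=O)C#CCCc1ccc(OCc2ccccc2)c(OC)c1
F3 | step 8 | dimethyl 3,3'-methylenebis{2-[2-(4-benzyloxy-3-methoxyphenyl)ethyl]-4,6-dimethoxy-6-(trimethylsilyloxy)cyclohexa-1,4-diene-1-carboxylate} | COC(=O)C1=C(CCc2ccc(OCc3ccccc3)c(OC)c2)C(CC2C(OC)=CC(OC)(O[Si](C)(C)C)C(C(=O)OC)=C2CCc2ccc(OCc3ccccc3)c(OC)c2)C(OC)=CC1(OC)O[Si](C)(C)C
F4 | step 8 | dimethyl 3,3'-methylenebis{2-[2-(4-benzyloxy-3-methoxyphenyl)ethyl]-6-hydroxy-4-methoxybenzoate} | COC(=O)c1c(O)cc(OC)c(Cc2c(OC)cc(O)c(C(=O)OC)c2CCc2ccc(OCc3ccccc3)c(OC)c2)c1CCc1ccc(OCc2ccccc2)c(OC)c1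
F5 | step 8 | 3,3'-methylenebis{2-[2-(4-benzyloxy-3-methoxyphenyl)ethyl]-6-hydroxy-4-methoxybenzoic acid} | O=C(O)c1c(O)cc(OC)c(Cc2c(OC)cc(O)c(C(=O)O)c2CCc2ccc(OCc3ccccc3)c(OC)c2)c1CCc1ccc(OCc2ccccc2)c(OC)c1
F6 | step 7 | 1-(benzyloxy)-4-{2-[3,5-dimethoxy-2-nitro-3-(trimethylsilyloxy)cyclohex-4-en-1-yl]ethyl}-2-methoxybenzene | COC1(O[Si](C)(C)C)C=C(OC)CC(CCc2ccc(OCc3ccccc3)c(OC)c2)C1[N+](=O)[O-]
F7 | step 7 | 5-[2-(4-benzyloxy-3-methoxyphenyl)ethyl]-3-methoxy-6-nitrocyclohex-2-en-1-one | O=C1C=C(OC)CC(CCc2ccc(OCc3ccccc3)c(OC)c2)C1[N+](=O)[O-]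
F8 | step 7 | 3-[2-(4-benzyloxy-3-methoxyphenyl)ethyl]-5-methoxyphenol | COc1cc(O)cc(CCc2ccc(OCc3ccccc3)c(OC)c2)c1
F9 | step 5 | N1,N5-dimethoxy-N1,N5-dimethylpentanediamide | CON(C)C(=O)CCCC(=O)N(C)OC
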